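## Structural features

Methylarzanol is built from two fully substituted six-membered rings joined by one methylene. Ring A is a 2-methoxy-4H-pyran-4-one with ethyl at C6 and methyl at C5. Ring B is a phloroglucinol whose three carbon positions carry the bridge (C1'), a prenyl group (C3') and an acetyl group (C5'); the bridge runs from C3 of ring A to C1' of ring B. The molecule has no stereocentre and no stereogenic double bond, because the prenyl alkene ends in two methyl groups, so no two stereocentres stand next to each other. The problem is therefore one of regiochemistry and functional-group tolerance.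

Several groups are fragile. The 2-methoxy-4-pyranone is a vinylogous carbonate that strong acid or nucleophiles convert into the 4-hydroxy-2-pyranone. The prenyl alkene is lost on hydrogenation and cyclises onto an ortho phenol under acid. The free acylphloroglucinol is an easily oxidised ambident nucleophile, and the bridge between two enol-like rings can be cleaved or scrambled by forcing acid or base.

The real difficulty is to place three different carbon substituents around ring B without isomers and to fix the methyl group on the C2 oxygen of ring A, not on the C4 oxygen. The key step uses the fact that O1, C6 (ethyl) and C5 (methyl) of ring A are the enol of symmetrical pentan-3-one, while C2–C3–C4 with the benzylic carbon on C3 is a substituted malonyl unit. Ring A then arises by forming C4–C5 and O1–C2. The plan also uses the symmetry of ring B: once C1' is alkylated, the two remaining ring carbons are equivalent, so acetyl and then prenyl can each enter at only one place.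

## Logic of the disconnections

**16 to 14 and 15.** The bond between C3' of ring B and the prenyl CH2 is cut last in the forward sense, because the prenyl alkene would not survive hydrogenolysis or Lewis acid. In 14 only one ring carbon still bears hydrogen, so the site of alkylation is fixed by the structure. The forward step must achieve C-alkylation of an ambident phenolate in preference to O-alkylation, under a base that leaves the methoxypyranone alone.

**14 to 13.** The C5'–acetyl bond is cut. Ring B of 13 is symmetrical about the C1'–C4' axis, so its two open positions are the same and one regioisomer must result. The forward step needs a single acylation under a Lewis acid mild enough for the 2-methoxy-4-pyranone and the methylene bridge.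

**13 to 12 to 11.** The three O–benzyl bonds are cut, then the O–CH3 bond on the C2 oxygen. The phenols must be masked while the pyranone oxygen is methylated, and benzyl ethers come off by neutral hydrogenolysis, which the methoxypyranone tolerates as long as no prenyl group is present. Removing the methyl group returns the 4-hydroxy-2-pyranone tautomer, the form a ring synthesis delivers directly. The forward methylation must occur at the lactone carbonyl oxygen and not at the 4-hydroxyl.

**11 to 7 and 9.** Ring A is opened across C4–C5 and O1–C2. This is the strategic cut: it divides the pyranone into a three-carbon bis-electrophile that already carries the whole of ring B and a three-atom C–C–O nucleophile from a five-carbon ketone. The gain is one ring and two skeletal bonds in a single operation from two simple parts. The forward step must acylate on carbon before oxygen and must not let the electron-rich ring B or its ortho ethers react with the acyl chlorides.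

**7 to 6 to 5.** The two C–Cl bonds are traced to the diacid 6, and its two carboxyl groups to the cyclic acylal 5. This keeps the malonyl unit in a stable, crystalline form until just before use. The chlorination must be neutral, because ring B is nucleophilic enough to be attacked by electrophilic chlorinating media.

**5 to 2 and 3.** The bond between the benzylic carbon and the malonyl carbon is cut and traced through the alkene 4 to a carbonyl condensation. A benzylic halide of this ring would be too labile for an alkylation, whereas the aldehyde 2 is stable. The forward step needs a conjugate reduction that does not touch the benzyl ethers.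

**2 to 1, and 9 to 8.** The O–benzyl bonds of 2 and the O–Si bond of 9 are cut to reach purchasable materials. The symmetry of 8 means that only one constitutional enol ether can form.

## Other disconnections considered

**Alternative 1:** Ring B is cut across C3'–C4' and C1'–C2', with C4'–C5' closing in the same cascade. In the forward sense the cyclobutenone A2, which carries the finished ring A, is heated with the siloxyalkyne A3. Ring opening of A2, cycloaddition, a second ring opening and six-electron closure (Danheiser benzannulation) would give the phenol A1.
- In its favour: the prenyl group arrives on a defined carbon through A3, with no ambident phenolate alkylation. On this point the alternative is better than the chosen plan. The cascade is thermal and neutral, which suits the methoxypyranone at least as well as the chosen end game.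
- Against it: A2 is the mono-silyl enol ether of a 2-substituted cyclobutane-1,3-dione bearing the whole pyranone. Ring A must therefore be made first by some other method and then elaborated over several steps, and A3 needs ynolate chemistry. A1 still lacks the acetyl group at C5', which would have to be introduced by a Lewis-acid acylation next to a prenyl group flanked by phenols, inviting chroman formation. The chosen plan avoids this by acetylating before prenylating.
- Comparison: the two plans are equal in reliability of the ring-forming mechanism. The alternative is better for prenyl placement and worse for the acetyl group. It is clearly longer, since both partners are multi-step compounds.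

**Alternative 2:** Ring A is cut across C3–C4 and O1–C2, the same two bonds in a different polarity pairing. Heating the dioxinone A5 releases an acyl-substituted ketene that adds across the silyl ketene acetal A6. Loss of the silyloxy group from the cycloadduct would give A4, which is the same compound as 12.
- In its favour: the methoxy group is placed on the C2 oxygen by construction, so no ambident O-methylation is needed. On this point the alternative is better than the chosen plan. The C5/C6 substitution is again drawn from a simple propionyl unit, which is equal.
- Against it: A5 is not a stock compound and needs two or three steps. A6 is moisture-sensitive. The thermolysis requires heating above 100 °C. The cycloadduct can lose the methoxy group instead of the silyloxy group, which would lead back to the 4-hydroxy-2-pyranone series. Open-chain C-acylation and dimerisation of the ketene compete.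
- Comparison: the alternative saves the methylation step but spends steps on A5, so step economy is about equal. From A4 onward the end game is identical. The chosen annulation runs at low temperature with a partitioning problem (C- before O-acylation) that the substrate settles by itself, whereas the alternative has a leaving-group choice that is not secured.

**Alternative 3:** Ring B is cut at C5'–C6', between the acetyl-bearing carbon and the hydroxyl-bearing carbon next to C1'. Under Mg(OMe)2 the triketo ester A8 would form a chelated polyenolate, its C6 would attack the ester carbonyl in a Claisen condensation, and enolisation would give A7, which is the same compound as 14.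
- In its favour: the acetyl group is in place by construction, so no Friedel–Crafts acylation is run on a substrate holding the acid-sensitive methoxypyranone. On this point the alternative is better than the chosen plan. The methoxide medium can only exchange the 2-methoxy group degenerately.
- Against it: A8 requires polyanion chemistry on a chain that already carries ring A. Such polycarbonyl chains also lactonise through an enol oxygen to 4-hydroxy-2-pyranones, and the ester carbonyl sits next to a substituted carbon, which slows the desired closure.
- Comparison: the final prenylation is still needed, so the alternative is equal to the chosen plan there. It is poorer in step economy, because ring A has to be made first and then extended by a four-carbonyl chain.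

Key step: step 6

Remark on the chemistry: the precursor pair and the annulation product were checked atom by atom and needed no correction. The geometry of the enol ether has no bearing on the product, and 9 is drawn as its predominant Z isomer.

Remark on the design: the malonyl precursor 7 is reached through Meldrum's acid, one step shorter than a diester route, and is chlorinated under neutral conditions. Its ring B is electron-rich enough to be formylated by chloroiminium catalysts, and its ortho benzyl ethers could lactonise onto an acyl chloride under acid or heat.

## Route

Step 1
Reactants: 1 2,4,6-trihydroxybenzaldehyde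
Product: 2 2,4,6-tris(benzyloxy)benzaldehyde
Conditions: BnBr (3.6 equiv), K2CO3 (4 equiv), DMF, 70 °C
Reagents that add atoms: benzyl bromide, BrCc1ccccc1
Why: Williamson ether synthesis; excess halide and carbonate in warm DMF also alkylate the two chelated ortho hydroxyls, and the formyl group lowers the ring nucleophilicity so that C-benzylation should stay a minor pathway.

Step 2
Reactants: 2 2,4,6-tris(benzyloxy)benzaldehyde; 3 Meldrum's acid (2,2-dimethyl-1,3-dioxane-4,6-dione)
Product: 5 5-[2,4,6-tris(benzyloxy)benzyl]-2,2-dimethyl-1,3-dioxane-4,6-dione, via arylidene Meldrum's acid 4 (not isolated)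
Conditions: Hantzsch ester (1.1 equiv), L-proline (20 mol%), CH2Cl2–EtOH, rt
Reagents that add atoms: none
Why: Three-component reductive alkylation: amine-catalysed Knoevenagel condensation gives the doubly activated alkene 4, which accepts hydride from the dihydropyridine in a conjugate transfer hydrogenation; no hydrogen gas or metal is present, so the benzyl ethers are untouched.

Step 3
Reactants: 5 5-[2,4,6-tris(benzyloxy)benzyl]-2,2-dimethyl-1,3-dioxane-4,6-dione
Product: 6 2-[2,4,6-tris(benzyloxy)benzyl]malonic acid
Conditions: 2 M aq. HCl, THF, 45 °C
Reagents that add atoms: water, O
Why: Acid-catalysed hydrolysis of the cyclic acylal releases acetone and the malonic acid; the temperature is well below that at which a monoalkylmalonic acid decarboxylates, and aryl benzyl ethers resist dilute aqueous acid.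

Step 4
Reactants: 6 2-[2,4,6-tris(benzyloxy)benzyl]malonic acid
Product: 7 2-[2,4,6-tris(benzyloxy)benzyl]malonyl dichloride
Conditions: Me2C=C(Cl)NMe2 (2.2 equiv), CH2Cl2, 0 °C → rt; concentrate, use crude at once
Reagents that add atoms: 1-chloro-N,N,2-trimethylprop-1-en-1-amine, CC(C)=C(Cl)N(C)C
Why: Acid chloride formation with an α-chloroenamine: each carboxyl adds to the reagent and chloride collapses the acyloxyiminium to the acyl chloride and a neutral amide; no HCl, no formamide-derived chloroiminium and no heat are involved, which protects the nucleophilic ring B and the ortho benzyl ethers.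

Step 5
Reactants: 8 pentan-3-one
Product: 9 (Z)-trimethyl(pent-2-en-3-yloxy)silane
Conditions: Me3SiCl, Et3N, DMF, 80 °C; distil
Reagents that add atoms: chlorotrimethylsilane, C[Si](C)(C)Cl
Why: Silyl enol ether formation under equilibrating conditions; the symmetrical ketone can give only one constitutional isomer, the Z isomer should predominate, and any E isomer leads to the same product in step 6.

Step 6
Reactants: 7 2-[2,4,6-tris(benzyloxy)benzyl]malonyl dichloride; 9 (Z)-trimethyl(pent-2-en-3-yloxy)silane
Product: 11 6-ethyl-4-hydroxy-5-methyl-3-[2,4,6-tris(benzyloxy)benzyl]-2H-pyran-2-one, via diketo acid chloride 10 (not isolated)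
Conditions: 9 (1.5 equiv), Et2O–CH2Cl2, −78 °C → rt, 16 h
Reagents that add atoms: none
Why: The nucleophilic enol ether carbon of 9 attacks one acyl chloride of 7 (or the chlorocarbonyl ketene in equilibrium with it), chloride removes the silyl group as Me3SiCl, and the open-chain diketo acid chloride 10 results with the C4–C5 bond in place. Enolisation of the ethyl ketone of 10 brings its oxygen within reach of the second acyl chloride; addition–elimination at that trigonal carbon is a 6-exo-trig lactonisation that forms O1–C2 and closes ring A, and tautomerisation of the pyran-2,4-dione gives the 4-hydroxy-2-pyranone 11. The closest known reaction type is the annulation of ketone silyl enol ethers with malonyl and alkylmalonyl dichlorides to 4-hydroxy-2-pyranones. No stereocentre is created in 11: the two sp3 centres of 10 both become enol carbons, and the geometry of 9 is lost at C5. The selectivity needed is C-acylation before O-acylation and a single α-carbon; the first follows from the carbon nucleophilicity of a silyl enol ether toward acyl chlorides at low temperature without base, the second from the symmetry of the parent ketone. Ring B cannot be C-acylated intramolecularly because both positions ortho to the side chain carry benzyloxy groups, and the absence of Lewis acid and heat should keep those ethers from lactonising onto the acyl chloride.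

Step 7
Reactants: 11 6-ethyl-4-hydroxy-5-methyl-3-[2,4,6-tris(benzyloxy)benzyl]-2H-pyran-2-one
Product: 12 6-ethyl-2-methoxy-5-methyl-3-[2,4,6-tris(benzyloxy)benzyl]-4H-pyran-4-one
Conditions: MeOTf (2 equiv), CH2Cl2, 0 °C → rt; aq. NaHCO3
Reagents that add atoms: methyl trifluoromethanesulfonate, COS(=O)(=O)C(F)(F)F
Why: O-Methylation of the neutral hydroxypyranone by a hard electrophile occurs at its most basic site, the lactone carbonyl oxygen, and proton loss from the 4-hydroxyl then gives the 2-methoxy-4-pyranone; this preference is established for 3,5-disubstituted 4-hydroxy-2-pyranones, and any 4-methoxy-2-pyranone isomer should be separable by chromatography. The triflic acid stays paired with the basic pyranone carbonyl until the bicarbonate wash, so the benzyl ethers are not exposed to free strong acid.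

Step 8
Reactants: 12 6-ethyl-2-methoxy-5-methyl-3-[2,4,6-tris(benzyloxy)benzyl]-4H-pyran-4-one
Product: 13 6-ethyl-2-methoxy-5-methyl-3-(2,4,6-trihydroxybenzyl)-4H-pyran-4-one
Conditions: H2 (1 atm), Pd/C (10% palladium on carbon), EtOAc–MeOH, rt; keep under argon
Reagents that add atoms: none
Why: Hydrogenolysis of aryl benzyl ethers; the tetrasubstituted, vinylogous-ester double bonds of ring A and the C–C bonds of the bridge are not reduced at atmospheric pressure, and the air-sensitive triol is taken on without delay.

Step 9
Reactants: 13 6-ethyl-2-methoxy-5-methyl-3-(2,4,6-trihydroxybenzyl)-4H-pyran-4-one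
Product: 14 3-[(3-acetyl-2,4,6-trihydroxyphenyl)methyl]-6-ethyl-2-methoxy-5-methyl-4H-pyran-4-one
Conditions: Ac2O (1.05 equiv), BF3·OEt2 (3 equiv), 1,4-dioxane, 0 °C → rt; 10% aq. NaOAc
Reagents that add atoms: acetic anhydride, CC(=O)OC(C)=O
Why: Friedel–Crafts C-acylation of a 2-alkylphloroglucinol; the two open ring positions are equivalent, so one regioisomer must form, the first acetyl group deactivates the ring, and the limited amount of anhydride guards against a second acylation. Low temperature and a short reaction time are chosen to spare the methoxypyranone, whose carbonyl ties up part of the Lewis acid.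

Step 10
Reactants: 14 3-[(3-acetyl-2,4,6-trihydroxyphenyl)methyl]-6-ethyl-2-methoxy-5-methyl-4H-pyran-4-one; 15 prenyl bromide (1-bromo-3-methylbut-2-ene)
Product: 16 methylarzanol, 3-{[3-acetyl-2,4,6-trihydroxy-5-(3-methylbut-2-en-1-yl)phenyl]methyl}-6-ethyl-2-methoxy-5-methyl-4H-pyran-4-one
Conditions: DBU (1.1 equiv), THF, 0 °C → rt
Reagents that add atoms: none
Why: C-Alkylation of the acylphloroglucinol anion, a vinylogous enolate, by SN2 displacement on the allylic bromide at the only ring carbon that still bears hydrogen, followed by re-aromatising tautomerisation; the amidine base is non-nucleophilic and should not attack the methoxypyranone. A modest conversion with recovery of 14 is expected, as is usual for this reaction type.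

## Compound list

1 | 2,4,6-trihydroxybenzaldehyde | O=Cc1c(O)cc(O)cc1O | starting material
2 | 2,4,6-tris(benzyloxy)benzaldehyde | O=Cc1c(OCc2ccccc2)cc(OCc2ccccc2)cc1OCc1ccccc1 | intermediate
3 | Meldrum's acid (2,2-dimethyl-1,3-dioxane-4,6-dione) | CC1(C)OC(=O)CC(=O)O1 | starting material
4 | 5-[2,4,6-tris(benzyloxy)benzylidene]-2,2-dimethyl-1,3-dioxane-4,6-dione (formed and consumed in step 2) | CC1(C)OC(=O)C(=Cc2c(OCc3ccccc3)cc(OCc3ccccc3)cc2OCc2ccccc2)C(=O)O1 | intermediate
5 | 5-[2,4,6-tris(benzyloxy)benzyl]-2,2-dimethyl-1,3-dioxane-4,6-dione | CC1(C)OC(=O)C(Cc2c(OCc3ccccc3)cc(OCc3ccccc3)cc2OCc2ccccc2)C(=O)O1 | intermediate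
6 | 2-[2,4,6-tris(benzyloxy)benzyl]malonic acid | OC(=O)C(Cc1c(OCc2ccccc2)cc(OCc2ccccc2)cc1OCc1ccccc1)C(O)=O | intermediate
7 | 2-[2,4,6-tris(benzyloxy)benzyl]malonyl dichloride | O=C(Cl)C(Cc1c(OCc2ccccc2)cc(OCc2ccccc2)cc1OCc1ccccc1)C(Cl)=O | intermediate
8 | pentan-3-one | CCC(=O)CC | starting material
9 | (Z)-trimethyl(pent-2-en-3-yloxy)silane | C/C=C(/CC)O[Si](C)(C)C | intermediate
10 | 4-methyl-3,5-dioxo-2-[2,4,6-tris(benzyloxy)benzyl]heptanoyl chloride (mixture of stereoisomers, both centres lost on ring closure; formed and consumed in step 6) | CCC(=O)C(C)C(=O)C(Cc1c(OCc2ccccc2)cc(OCc2ccccc2)cc1OCc1ccccc1)C(Cl)=O | intermediate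
11 | 6-ethyl-4-hydroxy-5-methyl-3-[2,4,6-tris(benzyloxy)benzyl]-2H-pyran-2-one | CCc1oc(=O)c(Cc2c(OCc3ccccc3)cc(OCc3ccccc3)cc2OCc2ccccc2)c(O)c1C | intermediate
12 | 6-ethyl-2-methoxy-5-methyl-3-[2,4,6-tris(benzyloxy)benzyl]-4H-pyran-4-one | CCc1oc(OC)c(Cc2c(OCc3ccccc3)cc(OCc3ccccc3)cc2OCc2ccccc2)c(=O)c1C | intermediate
13 | 6-ethyl-2-methoxy-5-methyl-3-(2,4,6-trihydroxybenzyl)-4H-pyran-4-one | CCc1oc(OC)c(Cc2c(O)cc(O)cc2O)c(=O)c1C | intermediate
14 | 3-[(3-acetyl-2,4,6-trihydroxyphenyl)methyl]-6-ethyl-2-methoxy-5-methyl-4H-pyran-4-one | CCc1oc(OC)c(Cc2c(O)cc(O)c(C(C)=O)c2O)c(=O)c1C | intermediate
15 | prenyl bromide (1-bromo-3-methylbut-2-ene) | CC(C)=CCBr | starting material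
16 | methylarzanol, 3-{[3-acetyl-2,4,6-trihydroxy-5-(3-methylbut-2-en-1-yl)phenyl]methyl}-6-ethyl-2-methoxy-5-methyl-4H-pyran-4-one (no stereocentre) | CCc1oc(OC)c(Cc2c(O)c(CC=C(C)C)c(O)c(C(C)=O)c2O)c(=O)c1C | target

## Step count and least certain steps

Total step count: 10. Longest linear sequence: 9 steps (steps 1 to 4 and 6 to 10). Step 5 is a one-step side branch that joins at step 6.

**Step 6 (key step).** The most likely failure is consumption of the bis-acyl chloride before the hindered enol ether has acylated on carbon. This could happen by loss of HCl to a ketene that oligomerises, or by lactonisation of an ortho benzyloxy oxygen onto an acyl chloride with loss of the benzyl group. Protodesilylation of 9 by the HCl released in the ring closure would add to the problem. The fallback keeps the same (3+3) ring construction but attaches ring B afterwards. It sets out from 9 and 2 and returns at 11. Enol ether 9 and commercial malonyl dichloride (Et2O, −78 °C → rt) should give 6-ethyl-4-hydroxy-5-methyl-2H-pyran-2-one F1. Reductive alkylation of F1 at C3 with aldehyde 2 (Hantzsch ester, L-proline cat., CH2Cl2–EtOH, rt to 40 °C; Knoevenagel condensation followed by transfer hydrogenation in the same flask) should then give 11.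

**Step 10.** The ambident phenolate may alkylate on oxygen, or at the already substituted C1' with dearomatisation, or more than once, leaving little of the C3' product. The fallback replaces direct C-alkylation by O-alkylation and a sigmatropic shift. It sets out from 14 and returns at 16. Tsuji–Trost O-alkylation of 14 with tert-butyl 2-methylbut-3-en-2-yl carbonate (Pd(PPh3)4 cat., a zerovalent palladium complex, THF, 0 °C) should give the tertiary allyl ether at the hydroxyl para to the acetyl group, 3-{[3-acetyl-2,4-dihydroxy-6-(2-methylbut-3-en-2-yloxy)phenyl]methyl}-6-ethyl-2-methoxy-5-methyl-4H-pyran-4-one F2. An aromatic Claisen rearrangement (toluene, 100 °C) would move the allyl unit to the adjacent free carbon with allylic inversion and so deliver the normal prenyl group of 16. Etherification at the other hydroxyl that flanks the same carbon would converge on 16 as well.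

**Step 9.** The Lewis acid may demethylate or hydrolyse the methoxypyranone through its activated carbonyl complex, a second acetyl group may enter, or the methylene bridge may scramble. The fallback moves the acylation in front of the debenzylation and uses no metal Lewis acid. It sets out from 12 and returns at 14. Acylation of the still benzylated, highly activated ring of 12 with the mixed anhydride from AcOH and (CF3CO)2O (CH2Cl2, 0 °C → rt) should give 3-{[3-acetyl-2,4,6-tris(benzyloxy)phenyl]methyl}-6-ethyl-2-methoxy-5-methyl-4H-pyran-4-one F3. Hydrogenolysis (H2, Pd/C, EtOAc–MeOH, rt) would then give 14; the chelated, vinylogous-acid ketone should resist reduction.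

**Step 3.** The acidic ring opening may be incomplete, or the malonic acid may partly decarboxylate to the arylpropanoic acid. The fallback is the diester sequence. It sets out from 2 and returns at 6. Knoevenagel condensation of 2 with dimethyl malonate (piperidine, AcOH, toluene, reflux with water removal) should give dimethyl 2-[2,4,6-tris(benzyloxy)benzylidene]malonate F4. Conjugate reduction (NaBH4, MeOH–THF, 0 °C) should give dimethyl 2-[2,4,6-tris(benzyloxy)benzyl]malonate F5, and saponification (KOH, MeOH–H2O, then cold dilute HCl) would give 6.

## Further compounds

F1 | step 6 | 6-ethyl-4-hydroxy-5-methyl-2H-pyran-2-one | CCc1oc(=O)cc(O)c1C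
F2 | step 10 | 3-{[3-acetyl-2,4-dihydroxy-6-(2-methylbut-3-en-2-yloxy)phenyl]methyl}-6-ethyl-2-methoxy-5-methyl-4H-pyran-4-one | CCc1oc(OC)c(Cc2c(OC(C)(C)C=C)cc(O)c(C(C)=O)c2O)c(=O)c1C
F3 | step 9 | 3-{[3-acetyl-2,4,6-tris(benzyloxy)phenyl]methyl}-6-ethyl-2-methoxy-5-methyl-4H-pyran-4-one | CCc1oc(OC)c(Cc2c(OCc3ccccc3)cc(OCc3ccccc3)c(C(C)=O)c2OCc2ccccc2)c(=O)c1C
F4 | step 3 | dimethyl 2-[2,4,6-tris(benzyloxy)benzylidene]malonate | COC(=O)C(=Cc1c(OCc2ccccc2)cc(OCc2ccccc2)cc1OCc1ccccc1)C(=O)OC
F5 | step 3 | dimethyl 2-[2,4,6-tris(benzyloxy)benzyl]malonate | COC(=O)C(Cc1c(OCc2ccccc2)cc(OCc2ccccc2)cc1OCc1ccccc1)C(=O)OC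
A1 | alternative 1 | 6-ethyl-3-{[4-hydroxy-3-(3-methylbut-2-enyl)-2,6-bis(triisopropylsilyloxy)phenyl]methyl}-2-methoxy-5-methyl-4H-pyran-4-one | Oc1cc(O[Si](C(C)C)(C(C)C)C(C)C)c(Cc2c(OC)oc(CC)c(C)c2=O)c(O[Si](C(C)C)(C(C)C)C(C)C)c1CC=C(C)C
A2 | alternative 1 | 2-[(6-ethyl-2-methoxy-5-methyl-4-oxo-4H-pyran-3-yl)methyl]-3-(triisopropylsilyloxy)cyclobut-2-en-1-one | O=C1CC(O[Si](C(C)C)(C(C)C)C(C)C)=C1Cc1c(OC)oc(CC)c(C)c1=O
A3 | alternative 1 | triisopropyl[(5-methylhex-4-en-1-yn-1-yl)oxy]silane | CC(C)=CCC#CO[Si](C(C)C)(C(C)C)C(C)C
A4 | alternative 2 | 6-ethyl-2-methoxy-5-methyl-3-[2,4,6-tris(benzyloxy)benzyl]-4H-pyran-4-one (identical with 12) | CCc1oc(OC)c(Cc2c(OCc3ccccc3)cc(OCc3ccccc3)cc2OCc2ccccc2)c(=O)c1C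
A5 | alternative 2 | 6-ethyl-2,2,5-trimethyl-4H-1,3-dioxin-4-one | CCC1=C(C)C(=O)OC(C)(C)O1
A6 | alternative 2 | {[1-methoxy-3-[2,4,6-tris(benzyloxy)phenyl]prop-1-en-1-yl]oxy}trimethylsilane (either double-bond isomer) | COC(O[Si](C)(C)C)=CCc1c(OCc2ccccc2)cc(OCc2ccccc2)cc1OCc1ccccc1
A7 | alternative 3 | 3-[(3-acetyl-2,4,6-trihydroxyphenyl)methyl]-6-ethyl-2-methoxy-5-methyl-4H-pyran-4-one (identical with 14) | CCc1oc(OC)c(Cc2c(O)cc(O)c(C(C)=O)c2O)c(=O)c1C
A8 | alternative 3 | methyl 2-[(6-ethyl-2-methoxy-5-methyl-4-oxo-4H-pyran-3-yl)methyl]-3,5,7-trioxooctanoate (racemic, drawn as the keto form) | COC(=O)C(Cc1c(OC)oc(CC)c(C)c1=O)C(=O)CC(=O)CC(C)=O
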